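**Plan**

1. The target is read as (R)-(4-hydroxyphenyl)[(1S,2S,3R)-indan-1-yl]methanol: indane C1 carries the carbinol, C2 the 3,5-dihydroxyphenyl and C3 the 4-hydroxyphenyl group, with the C2 aryl trans to the C3 aryl and cis to the C1 side chain.
2. Retrosynthesis cuts, in order: the six O-benzyl groups; the carbinol C–H (aryl ketone); the C1–H and carbinol C–O pair across an exocyclic C1=CH–Ar alkene; that alkene (benzyl Grignard addition and dehydration) back to a trans-2,3-diarylindan-1-one and then its indenone.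
3. The indenone is cut at both aryl–carbon bonds of the five-membered ring, C7a–C1 and C3a–C3, into 2,4-bis(benzyloxy)-1-iodobenzene and the anhydride of a 2,3-diarylacrylic acid (Perkin condensation).
4. Enabling feature: in resorcinol ring A, C3a lies ortho to the C4 oxygen, and C7a lies next to C7–H and meta to both oxygens. These are the ipso carbon and the only free ortho carbon of an ortho-alkoxy aryl iodide, and C1–C2–C3 at enone level is an α-aryl cinnamoyl unit, so palladium/norbornene catalysis can acylate the ortho C–H and close at the ipso carbon.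
5. Forward order: acid, anhydride, one-step annulation of the five-membered ring onto ring A with two aryl groups in place, then the fourth aryl and the carbinol. Benzyl ethers are carried throughout because the final p-hydroxybenzylic alcohol would not survive Lewis-acidic ether cleavage.
6. Stereochemistry: C3 from an oxazaborolidine reduction relayed by a suprafacial 1,3-hydrogen shift; C2 by equilibration to trans; C1 by hydroboration anti to the C2 aryl; the carbinol by a second oxazaborolidine reduction.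

Key step: step 5

Remark: the sense of the oxazaborolidine reduction in step 6 is assigned from the standard model (larger carbonyl substituent: the aryl-bearing alkene carbon in 9); the mirror-image catalyst would be taken if the model proved reversed. For step 12, one calibration run settles the choice of catalyst enantiomer.

Step 1
Reactants: 1 (3,5-dihydroxyphenyl)acetic acid
Product: 3 [3,5-bis(benzyloxy)phenyl]acetic acid, via benzyl ester 2 (not isolated)
Conditions: BnBr (3.3 equiv), K2CO3, DMF, 60 °C; then NaOH aq., MeOH/THF, 60 °C; HCl work-up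
Reagents that add atoms: benzyl bromide, BrCc1ccccc1
Why: Williamson O-benzylation of both phenols and the carboxylate, followed by saponification of the benzyl ester in the same pot, is routine and creates no stereocentre.

Step 2
Reactants: 3 [3,5-bis(benzyloxy)phenyl]acetic acid; 4 4-(benzyloxy)benzaldehyde
Product: 5 (2E)-2-[3,5-bis(benzyloxy)phenyl]-3-[4-(benzyloxy)phenyl]prop-2-enoic acid
Conditions: Ac2O, Et3N, 120 °C; then H2O, 90 °C
Reagents that add atoms: none
Why: Perkin condensation of an arylacetic acid with an aromatic aldehyde should give the 2,3-diarylacrylic acid, the E isomer (carboxyl trans to the β-aryl, β-hydrogen cis to the carboxyl) being the usual major product; no stereocentre is formed.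

Step 3
Reactants: 5 (2E)-2-[3,5-bis(benzyloxy)phenyl]-3-[4-(benzyloxy)phenyl]prop-2-enoic acid (two molecules)
Product: 6 (2E)-2-[3,5-bis(benzyloxy)phenyl]-3-[4-(benzyloxy)phenyl]prop-2-enoic anhydride (symmetrical)
Conditions: DCC (0.5 equiv), CH2Cl2, 0 °C to rt
Reagents that add atoms: none
Why: carbodiimide dehydration of two acid molecules should give the symmetrical anhydride needed as acyl donor; no stereocentre is formed.

Step 4
Reactants: 7 1,3-bis(benzyloxy)benzene
Product: 8 2,4-bis(benzyloxy)-1-iodobenzene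
Conditions: NIS (1.05 equiv), TFA (10 mol%), MeCN, rt
Reagents that add atoms: N-iodosuccinimide, O=C1CCC(=O)N1I
Why: electrophilic aromatic iodination of the resorcinol diether should occur at C4, para to one and ortho to the other benzyloxy group; no stereocentre is formed.

Step 5
Reactants: 6 (2E)-2-[3,5-bis(benzyloxy)phenyl]-3-[4-(benzyloxy)phenyl]prop-2-enoic anhydride; 8 2,4-bis(benzyloxy)-1-iodobenzene
Product: 9 4,6-bis(benzyloxy)-2-[3,5-bis(benzyloxy)phenyl]-3-[4-(benzyloxy)phenyl]-1H-inden-1-one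
Conditions: Pd(OAc)2 (10 mol%), tri(2-furyl)phosphine (25 mol%), norbornene (1 equiv), Cs2CO3 (2.5 equiv), 6 (1.5 equiv), toluene, 100 °C
Reagents that add atoms: none
Why: Zerovalent palladium should add to the C–I bond of 8, norbornene inserts and the ortho C6–H is palladated to an aryl–norbornyl palladacycle, which the anhydride acylates at C6 through a tetravalent palladium intermediate (new bond C7a–C1 of 9); β-carbon elimination then expels norbornene and leaves an aryl–palladium bond at the former C1 of 8 beside the new enone. That aryl–palladium bond closes the five-membered ring at the enone β-carbon (new bond C3a–C3) in a formal 5-endo-trig Heck-type step, by carbopalladation and β-hydride elimination from the palladium enolate or, equivalently, by carbonate-assisted palladation of the β-C–H (cis to the carbonyl in the E-acyl unit) and reductive elimination, returning zerovalent palladium. The closest known reaction type is the palladium/norbornene-cooperative (Catellani-type) ortho-acylation/ipso-Heck annulation of aryl iodides with α,β-unsaturated carboxylic anhydrides to indenones. No stereocentre is created, since the indenone is planar; the stereocentres follow in steps 6 to 12. The step needs regiocontrol and a single ortho functionalization: the ortho benzyloxy group of 8 blocks one ortho site, so acylation can only occur at C6 (meta to both oxygens, a position electrophilic substitution does not reach), and the same group ensures norbornene extrusion after one acylation, while excess anhydride should suppress ipso termination before acylation.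

Step 6
Reactants: 9 4,6-bis(benzyloxy)-2-[3,5-bis(benzyloxy)phenyl]-3-[4-(benzyloxy)phenyl]-1H-inden-1-one
Product: 10 (1S)-4,6-bis(benzyloxy)-2-[3,5-bis(benzyloxy)phenyl]-3-[4-(benzyloxy)phenyl]-1H-inden-1-ol
Conditions: (R)-2-methyl-CBS-oxazaborolidine (20 mol%), BH3·SMe2 (0.7 equiv), THF, −20 °C; MeOH then aqueous work-up
Reagents that add atoms: none
Why: Corey–Bakshi–Shibata reduction should deliver hydride to one carbonyl face, the catalyst boron binding the oxygen lone pair on the benzo side (small, peri C7–H) and not on the side of the C2 aryl (large), which with the (R)-catalyst is expected to give the (1S)-indenol.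

Step 7
Reactants: 10 (1S)-4,6-bis(benzyloxy)-2-[3,5-bis(benzyloxy)phenyl]-3-[4-(benzyloxy)phenyl]-1H-inden-1-ol
Product: 12 (2R,3R)-4,6-bis(benzyloxy)-2-[3,5-bis(benzyloxy)phenyl]-3-[4-(benzyloxy)phenyl]-2,3-dihydro-1H-inden-1-one, via enol 11 (not isolated)
Conditions: DABCO (30 mol%), THF, 50 °C
Reagents that add atoms: none
Why: the amine-catalysed 1,3-prototropic shift of an indenol (ion pair, suprafacial) should carry the C1 hydrogen to C3 on the same face and so relay the carbinol configuration to the benzylic C3 stereocentre, after which enol 11 ketonizes and C2 equilibrates under the same base to the more stable trans arrangement of the two aryl groups.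

Step 8
Reactants: 12 (2R,3R)-4,6-bis(benzyloxy)-2-[3,5-bis(benzyloxy)phenyl]-3-[4-(benzyloxy)phenyl]-2,3-dihydro-1H-inden-1-one; 13 1-(benzyloxy)-4-(chloromethyl)benzene
Product: 15 (1S,2R,3R)-4,6-bis(benzyloxy)-1-[4-(benzyloxy)benzyl]-2-[3,5-bis(benzyloxy)phenyl]-3-[4-(benzyloxy)phenyl]-2,3-dihydro-1H-inden-1-ol, via Grignard reagent 14 (not isolated)
Conditions: 13, Mg, THF, 0 °C; then 12, LaCl3·2LiCl (1 equiv), THF, 0 °C; aq. NH4Cl
Reagents that add atoms: none
Why: 1,2-addition of the benzylic Grignard reagent, with LaCl3·2LiCl to favour addition over enolization at the acidic C2–H, is expected from the face anti to the C2 aryl and should give the (1S) tertiary alcohol with OH cis to that aryl (a stereocentre that step 9 removes).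

Step 9
Reactants: 15 (1S,2R,3R)-4,6-bis(benzyloxy)-1-[4-(benzyloxy)benzyl]-2-[3,5-bis(benzyloxy)phenyl]-3-[4-(benzyloxy)phenyl]-2,3-dihydro-1H-inden-1-ol
Product: 16 (1E,2R,3R)-4,6-bis(benzyloxy)-1-[4-(benzyloxy)benzylidene]-2-[3,5-bis(benzyloxy)phenyl]-3-[4-(benzyloxy)phenyl]-2,3-dihydro-1H-indene
Conditions: Burgess reagent (2 equiv), toluene, 70 °C
Reagents that add atoms: none
Why: Burgess dehydration is a syn elimination, and since C2–H is trans to the sulfamate only the benzylic CH2 hydrogens can be reached, so the exocyclic alkene should form, with E geometry (aryl turned away from the peri C7–H); no new stereocentre.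

Step 10
Reactants: 16 (1E,2R,3R)-4,6-bis(benzyloxy)-1-[4-(benzyloxy)benzylidene]-2-[3,5-bis(benzyloxy)phenyl]-3-[4-(benzyloxy)phenyl]-2,3-dihydro-1H-indene
Product: 18 (S)-[(1S,2S,3R)-4,6-bis(benzyloxy)-2-[3,5-bis(benzyloxy)phenyl]-3-[4-(benzyloxy)phenyl]-2,3-dihydro-1H-inden-1-yl][4-(benzyloxy)phenyl]methanol, via alkylborane 17 (not isolated)
Conditions: BH3·THF (3 equiv), THF, 0 °C to rt; then NaOH aq., H2O2, 0 °C to rt
Reagents that add atoms: hydrogen peroxide, OO
Why: hydroboration–oxidation of the trisubstituted stilbene-type alkene should place boron on the less substituted benzylic carbon and hydrogen on C1 by syn addition from the face anti to the adjacent C2 aryl, which sets C1 (side chain cis to the C2 aryl) and, from the E alkene, the (S)-carbinol after oxidation with retention.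

Step 11
Reactants: 18 (S)-[(1S,2S,3R)-4,6-bis(benzyloxy)-2-[3,5-bis(benzyloxy)phenyl]-3-[4-(benzyloxy)phenyl]-2,3-dihydro-1H-inden-1-yl][4-(benzyloxy)phenyl]methanol
Product: 19 [(1S,2S,3R)-4,6-bis(benzyloxy)-2-[3,5-bis(benzyloxy)phenyl]-3-[4-(benzyloxy)phenyl]-2,3-dihydro-1H-inden-1-yl][4-(benzyloxy)phenyl]methanone
Conditions: Dess–Martin periodinane (1.5 equiv), NaHCO3, CH2Cl2, 0 °C
Reagents that add atoms: none
Why: Dess–Martin oxidation under bicarbonate buffer should convert the secondary benzylic alcohol to the aryl ketone without acid or base strong enough to epimerize the now enolizable C1 centre; no new stereocentre.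

Step 12
Reactants: 19 [(1S,2S,3R)-4,6-bis(benzyloxy)-2-[3,5-bis(benzyloxy)phenyl]-3-[4-(benzyloxy)phenyl]-2,3-dihydro-1H-inden-1-yl][4-(benzyloxy)phenyl]methanone
Product: 20 (R)-[(1S,2S,3R)-4,6-bis(benzyloxy)-2-[3,5-bis(benzyloxy)phenyl]-3-[4-(benzyloxy)phenyl]-2,3-dihydro-1H-inden-1-yl][4-(benzyloxy)phenyl]methanol
Conditions: 2-methyl-CBS-oxazaborolidine (30 mol%, the enantiomer that gives 20), BH3·SMe2 (1 equiv), THF, −20 °C; MeOH then aqueous work-up
Reagents that add atoms: none
Why: Corey–Bakshi–Shibata reduction of the aryl ketone with the chosen catalyst enantiomer should give the (R)-carbinol, the substrate bias acting in the same sense because the C2 aryl shields the opposite face in the Felkin–Anh arrangement, and the non-basic conditions should leave C1 untouched.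

Step 13
Reactants: 20 (R)-[(1S,2S,3R)-4,6-bis(benzyloxy)-2-[3,5-bis(benzyloxy)phenyl]-3-[4-(benzyloxy)phenyl]-2,3-dihydro-1H-inden-1-yl][4-(benzyloxy)phenyl]methanol
Product: 21 (R)-[(1S,2S,3R)-2-(3,5-dihydroxyphenyl)-4,6-dihydroxy-3-(4-hydroxyphenyl)-2,3-dihydro-1H-inden-1-yl](4-hydroxyphenyl)methanol
Conditions: H2 (1 atm), 10% Pd/C, NaHCO3, EtOAc/MeOH, rt
Reagents that add atoms: none
Why: hydrogenolysis of the six benzyl ethers over Pd/C should free the phenols without touching the stereocentres, bicarbonate and a short reaction time being used because the p-hydroxybenzylic alcohol would ionize under acid (and then cyclize onto the C2 aryl) or be over-reduced.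

**Compound list**

1 | (3,5-dihydroxyphenyl)acetic acid | OC(=O)Cc1cc(O)cc(O)c1 | starting material
2 | benzyl [3,5-bis(benzyloxy)phenyl]acetate | O=C(Cc1cc(OCc2ccccc2)cc(OCc2ccccc2)c1)OCc1ccccc1 | intermediate
3 | [3,5-bis(benzyloxy)phenyl]acetic acid | OC(=O)Cc1cc(OCc2ccccc2)cc(OCc2ccccc2)c1 | intermediate
4 | 4-(benzyloxy)benzaldehyde | O=Cc1ccc(OCc2ccccc2)cc1 | starting material
5 | (2E)-2-[3,5-bis(benzyloxy)phenyl]-3-[4-(benzyloxy)phenyl]prop-2-enoic acid | OC(=O)/C(=C/c1ccc(OCc2ccccc2)cc1)c1cc(OCc2ccccc2)cc(OCc2ccccc2)c1 | intermediate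
6 | (2E)-2-[3,5-bis(benzyloxy)phenyl]-3-[4-(benzyloxy)phenyl]prop-2-enoic anhydride | O=C(OC(=O)/C(=C/c1ccc(OCc2ccccc2)cc1)c1cc(OCc2ccccc2)cc(OCc2ccccc2)c1)/C(=C/c1ccc(OCc2ccccc2)cc1)c1cc(OCc2ccccc2)cc(OCc2ccccc2)c1 | intermediate
7 | 1,3-bis(benzyloxy)benzene | c1ccc(COc2cccc(OCc3ccccc3)c2)cc1 | starting material
8 | 2,4-bis(benzyloxy)-1-iodobenzene | Ic1ccc(OCc2ccccc2)cc1OCc1ccccc1 | intermediate
9 | 4,6-bis(benzyloxy)-2-[3,5-bis(benzyloxy)phenyl]-3-[4-(benzyloxy)phenyl]-1H-inden-1-one | O=C1C(c2cc(OCc3ccccc3)cc(OCc3ccccc3)c2)=C(c2ccc(OCc3ccccc3)cc2)c2c(OCc3ccccc3)cc(OCc3ccccc3)cc21 | intermediate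
10 | (1S)-4,6-bis(benzyloxy)-2-[3,5-bis(benzyloxy)phenyl]-3-[4-(benzyloxy)phenyl]-1H-inden-1-ol | O[C@@H]1C(c2cc(OCc3ccccc3)cc(OCc3ccccc3)c2)=C(c2ccc(OCc3ccccc3)cc2)c2c(OCc3ccccc3)cc(OCc3ccccc3)cc21 | intermediate
11 | (1S)-5,7-bis(benzyloxy)-2-[3,5-bis(benzyloxy)phenyl]-1-[4-(benzyloxy)phenyl]-1H-inden-3-ol (enol) | c1ccccc1COc1ccc([C@@H]2c3c(OCc4ccccc4)cc(OCc4ccccc4)cc3C(O)=C2c2cc(OCc3ccccc3)cc(OCc3ccccc3)c2)cc1 | intermediate
12 | (2R,3R)-4,6-bis(benzyloxy)-2-[3,5-bis(benzyloxy)phenyl]-3-[4-(benzyloxy)phenyl]-2,3-dihydro-1H-inden-1-one | c1ccccc1COc1ccc([C@@H]2c3c(OCc4ccccc4)cc(OCc4ccccc4)cc3C(=O)[C@H]2c2cc(OCc3ccccc3)cc(OCc3ccccc3)c2)cc1 | intermediate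
13 | 1-(benzyloxy)-4-(chloromethyl)benzene | ClCc1ccc(OCc2ccccc2)cc1 | starting material
14 | [4-(benzyloxy)benzyl]magnesium chloride | Cl[Mg]Cc1ccc(OCc2ccccc2)cc1 | intermediate
15 | (1S,2R,3R)-4,6-bis(benzyloxy)-1-[4-(benzyloxy)benzyl]-2-[3,5-bis(benzyloxy)phenyl]-3-[4-(benzyloxy)phenyl]-2,3-dihydro-1H-inden-1-ol | c1ccccc1COc1ccc([C@@H]2c3c(OCc4ccccc4)cc(OCc4ccccc4)cc3[C@](O)(Cc3ccc(OCc4ccccc4)cc3)[C@H]2c2cc(OCc3ccccc3)cc(OCc3ccccc3)c2)cc1 | intermediate
16 | (1E,2R,3R)-4,6-bis(benzyloxy)-1-[4-(benzyloxy)benzylidene]-2-[3,5-bis(benzyloxy)phenyl]-3-[4-(benzyloxy)phenyl]-2,3-dihydro-1H-indene | c1ccccc1COc1ccc([C@@H]2c3c(OCc4ccccc4)cc(OCc4ccccc4)cc3/C(=C/c3ccc(OCc4ccccc4)cc3)[C@H]2c2cc(OCc3ccccc3)cc(OCc3ccccc3)c2)cc1 | intermediate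
17 | monoalkylborane of 16 (BH2 in place of the OH of 18, same configuration, drawn as monomer) | c1ccccc1COc1ccc([C@@H]2c3c(OCc4ccccc4)cc(OCc4ccccc4)cc3[C@@H]([C@H](B)c3ccc(OCc4ccccc4)cc3)[C@H]2c2cc(OCc3ccccc3)cc(OCc3ccccc3)c2)cc1 | intermediate
18 | (S)-[(1S,2S,3R)-4,6-bis(benzyloxy)-2-[3,5-bis(benzyloxy)phenyl]-3-[4-(benzyloxy)phenyl]-2,3-dihydro-1H-inden-1-yl][4-(benzyloxy)phenyl]methanol | c1ccccc1COc1ccc([C@@H]2c3c(OCc4ccccc4)cc(OCc4ccccc4)cc3[C@@H]([C@H](O)c3ccc(OCc4ccccc4)cc3)[C@H]2c2cc(OCc3ccccc3)cc(OCc3ccccc3)c2)cc1 | intermediate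
19 | [(1S,2S,3R)-4,6-bis(benzyloxy)-2-[3,5-bis(benzyloxy)phenyl]-3-[4-(benzyloxy)phenyl]-2,3-dihydro-1H-inden-1-yl][4-(benzyloxy)phenyl]methanone | c1ccccc1COc1ccc([C@@H]2c3c(OCc4ccccc4)cc(OCc4ccccc4)cc3[C@@H](C(=O)c3ccc(OCc4ccccc4)cc3)[C@H]2c2cc(OCc3ccccc3)cc(OCc3ccccc3)c2)cc1 | intermediate
20 | (R)-[(1S,2S,3R)-4,6-bis(benzyloxy)-2-[3,5-bis(benzyloxy)phenyl]-3-[4-(benzyloxy)phenyl]-2,3-dihydro-1H-inden-1-yl][4-(benzyloxy)phenyl]methanol | c1ccccc1COc1ccc([C@@H]2c3c(OCc4ccccc4)cc(OCc4ccccc4)cc3[C@@H]([C@@H](O)c3ccc(OCc4ccccc4)cc3)[C@H]2c2cc(OCc3ccccc3)cc(OCc3ccccc3)c2)cc1 | intermediate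
21 | (R)-[(1S,2S,3R)-2-(3,5-dihydroxyphenyl)-4,6-dihydroxy-3-(4-hydroxyphenyl)-2,3-dihydro-1H-inden-1-yl](4-hydroxyphenyl)methanol | Oc1ccc([C@@H]2c3c(O)cc(O)cc3[C@@H]([C@@H](O)c3ccc(O)cc3)[C@H]2c2cc(O)cc(O)c2)cc1 | target

**Totals and risks**

Total step count: 13. Longest linear sequence: 12 steps (1, 2, 3, 5, 6, 7, 8, 9, 10, 11, 12, 13).

Step 5 may fail through ipso termination before ortho acylation, through palladium-mediated C–H arylation of the ortho benzyl ether outrunning norbornene insertion, or through slow acyl transfer from the hindered anhydride. The five-membered ring would then be closed by a Nazarov cyclization on a ring A that already carries the carbonyl. Setting out from 5, amide coupling with N,O-dimethylhydroxylamine would give (2E)-2-[3,5-bis(benzyloxy)phenyl]-3-[4-(benzyloxy)phenyl]-N-methoxy-N-methylprop-2-enamide F1. [3,5-Bis(benzyloxy)phenyl]lithium F2 (from commercial 1-bromo-3,5-bis(benzyloxy)benzene and n-BuLi, THF, −78 °C) would add to it to give (2E)-1,2-bis[3,5-bis(benzyloxy)phenyl]-3-[4-(benzyloxy)phenyl]prop-2-en-1-one F3. BF3·OEt2 in CH2Cl2 should cyclize this aryl vinyl ketone at the activated ortho position of the ketone-bearing ring to the racemic trans-indanone F4, and DDQ (dioxane, 80 °C) would dehydrogenate it to indenone 9, where the route resumes.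

Step 6 may fail through poor facial discrimination of a ketone flanked by two sp2 carbons, which would erode the enantiomeric purity of everything downstream. The indenol would then be made racemic and resolved enzymatically. Setting out from 9, Luche reduction (NaBH4, CeCl3·7H2O, MeOH/THF, 0 °C) would give the racemic indenol F5. Candida antarctica lipase B with vinyl acetate (toluene, 40 °C) is expected by the Kazlauskas rule to acylate the (R)-alcohol to (1R)-4,6-bis(benzyloxy)-2-[3,5-bis(benzyloxy)phenyl]-3-[4-(benzyloxy)phenyl]-1H-inden-1-yl acetate F6 and leave (S)-indenol 10, which re-enters at step 7.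

Step 12 may fail through epimerization at C1 of the cis ketone (to the trans isomer) during oxidation or reduction, or through hydride delivery to the wrong carbonyl face. The ketone would then be avoided altogether. Setting out from 16, triplet energy transfer (Ir(ppy)3 or thioxanthone, violet LED, degassed MeCN/THF) should enrich the (1Z,2R,3R)-alkene F7, which is twisted out of conjugation by the peri C7–H and should therefore accumulate at the photostationary state. Hydroboration–oxidation of F7 under the conditions of step 10, via alkylborane F8 (again syn addition anti to the C2 aryl), should give the (R)-carbinol 20 directly, where the route resumes at step 13.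

**Further compounds**

F1 | step 5 | (2E)-2-[3,5-bis(benzyloxy)phenyl]-3-[4-(benzyloxy)phenyl]-N-methoxy-N-methylprop-2-enamide | CON(C)C(=O)/C(=C/c1ccc(OCc2ccccc2)cc1)c1cc(OCc2ccccc2)cc(OCc2ccccc2)c1
F2 | step 5 | [3,5-bis(benzyloxy)phenyl]lithium | [Li]c1cc(OCc2ccccc2)cc(OCc2ccccc2)c1
F3 | step 5 | (2E)-1,2-bis[3,5-bis(benzyloxy)phenyl]-3-[4-(benzyloxy)phenyl]prop-2-en-1-one | O=C(c1cc(OCc2ccccc2)cc(OCc2ccccc2)c1)/C(=C/c1ccc(OCc2ccccc2)cc1)c1cc(OCc2ccccc2)cc(OCc2ccccc2)c1
F4 | step 5 | racemic trans-4,6-bis(benzyloxy)-2-[3,5-bis(benzyloxy)phenyl]-3-[4-(benzyloxy)phenyl]-2,3-dihydro-1H-inden-1-one (1:1 mixture of 12 and the (2S,3S) enantiomer drawn here) | c1ccccc1COc1ccc([C@H]2c3c(OCc4ccccc4)cc(OCc4ccccc4)cc3C(=O)[C@@H]2c2cc(OCc3ccccc3)cc(OCc3ccccc3)c2)cc1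
F5 | step 6 | racemic 4,6-bis(benzyloxy)-2-[3,5-bis(benzyloxy)phenyl]-3-[4-(benzyloxy)phenyl]-1H-inden-1-ol | OC1C(c2cc(OCc3ccccc3)cc(OCc3ccccc3)c2)=C(c2ccc(OCc3ccccc3)cc2)c2c(OCc3ccccc3)cc(OCc3ccccc3)cc21
F6 | step 6 | (1R)-4,6-bis(benzyloxy)-2-[3,5-bis(benzyloxy)phenyl]-3-[4-(benzyloxy)phenyl]-1H-inden-1-yl acetate | CC(=O)O[C@H]1C(c2cc(OCc3ccccc3)cc(OCc3ccccc3)c2)=C(c2ccc(OCc3ccccc3)cc2)c2c(OCc3ccccc3)cc(OCc3ccccc3)cc21
F7 | step 12 | (1Z,2R,3R)-4,6-bis(benzyloxy)-1-[4-(benzyloxy)benzylidene]-2-[3,5-bis(benzyloxy)phenyl]-3-[4-(benzyloxy)phenyl]-2,3-dihydro-1H-indene | c1ccccc1COc1ccc([C@@H]2c3c(OCc4ccccc4)cc(OCc4ccccc4)cc3/C(=C\c3ccc(OCc4ccccc4)cc3)[C@H]2c2cc(OCc3ccccc3)cc(OCc3ccccc3)c2)cc1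
F8 | step 12 | monoalkylborane of F7 (BH2 in place of the OH of 20, same configuration, drawn as monomer) | c1ccccc1COc1ccc([C@@H]2c3c(OCc4ccccc4)cc(OCc4ccccc4)cc3[C@@H]([C@@H](B)c3ccc(OCc4ccccc4)cc3)[C@H]2c2cc(OCc3ccccc3)cc(OCc3ccccc3)c2)cc1
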